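**Plan**
1. Locants follow germacrane numbering: ring C1–C10, lactone carbonyl C12, exocyclic CH2 C13, methyls C14 (on C10) and C15 (on C4).
2. Cuts: the C6 ester C–O and the 4,5-epoxide last; then C11–C12 and C7–C8 in one event, which opens both the γ-lactone and the ten-membered ring; then C6–C7 and C3–C4.
3. Enabling feature: the α-methylene-γ-lactone fused at C7–C8 is the adduct of a 2-carboxyallyl metal and an aldehyde, so C13=C11=C7 becomes a terminal allene, C12 becomes CO2, and C8 with its oxygen becomes an aldehyde.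
4. Forward: (R)-citronellal (C8–C10, C1–C3, C14) is α-oxygenated, cleaved and joined by B-alkyl Suzuki coupling to a (Z)-iodobutenol (Z-C4=C5); alkynylation and SN2′ reduction give the allenyl carbinol; nickel/CO2 closes the carbocycle, then the lactone; epoxidation, acylation and desilylation finish.
5. Stereochemistry: C10 from the chiral pool; C9 and C6 by catalysis; C7 and C8 relayed in the key step from C6 (1,3-allylic strain) and C9 (Felkin–Anh); C4/C5 from the Z geometry plus 6-OH-directed epoxidation.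

Key step: step 14

Remark: the facial sense of the zinc–ProPhenol alkynylation (step 9) is assumed from the usual model and the antipodal ligand is used if the other carbinol forms; TBS = tert-butyldimethylsilyl, PMB = 4-methoxybenzyl.

**Step 1**
Reactants: 1 (R)-citronellal
Product: 3 (2R,3R)-3,7-dimethyl-2-[(phenylamino)oxy]oct-6-en-1-ol, via α-anilinooxy aldehyde 2 (not isolated)
Conditions: PhNO, L-proline (20 mol%), DMSO, rt; then NaBH4, EtOH, 0 °C
Reagents that add atoms: nitrosobenzene, O=Nc1ccccc1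
Why: Proline-catalysed enamine α-aminoxylation of an aldehyde, in which the L-proline enamine should be attacked by the oxygen of PhN=O on the face fixed by the carboxylic acid, setting (2R) under catalyst control whatever the β-methyl centre, and borohydride traps the labile α-oxy aldehyde.

**Step 2**
Reactants: 3 anilinooxy alcohol
Product: 4 (2R,3R)-3,7-dimethyloct-6-ene-1,2-diol
Conditions: Zn dust, AcOH, EtOH, rt
Reagents that add atoms: none
Why: Reductive N–O cleavage of an O-alkyl-N-arylhydroxylamine by zinc in acetic acid should free the diol and leave the trisubstituted alkene and both stereocentres untouched.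

**Step 3**
Reactants: 4 diol
Product: 5 (2R,3R)-1,2-bis(TBS-oxy)-3,7-dimethyloct-6-ene
Conditions: TBSOTf (2.5 equiv), 2,6-lutidine, CH2Cl2, −78 → 0 °C
Reagents that add atoms: tert-butyldimethylsilyl trifluoromethanesulfonate, CC(C)(C)[Si](C)(C)OS(=O)(=O)C(F)(F)F
Why: Silyl ether formation with a silyl triflate and a hindered pyridine base should silylate the hindered secondary hydroxyl as well as the primary one.

**Step 4**
Reactants: 5 bis-TBS ether
Product: 7 (4R,5R)-5,6-bis(TBS-oxy)-4-methylhexan-1-ol, via secondary ozonide 6 (not isolated)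
Conditions: O3, CH2Cl2, −78 °C; then NaBH4, MeOH, −78 °C → rt
Reagents that add atoms: ozone, [O-][O+]=O
Why: Ozonolysis with reductive borohydride work-up, in which the electron-rich trisubstituted alkene is the only ozone-reactive site and the silyl ethers are inert.

**Step 5**
Reactants: 7 primary alcohol
Product: 8 (2R,3R)-1,2-bis(TBS-oxy)-6-iodo-3-methylhexane
Conditions: I2, PPh3, imidazole, CH2Cl2, 0 °C → rt
Reagents that add atoms: iodine, II
Why: Appel-type iodination should convert the primary alcohol into the iodide by SN2 displacement of the alkoxyphosphonium ion.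

**Step 6**
Reactants: 9 but-2-yn-1-ol
Product: 11 (Z)-3-iodobut-2-en-1-ol, via cyclic vinylalanate 10 (not isolated)
Conditions: NaAlH2(OCH2CH2OMe)2, THF, 0 °C → rt; then I2, THF, −78 °C → rt
Reagents that add atoms: iodine, II
Why: Hydroxyl-directed trans-hydroalumination of a propargylic alcohol followed by iodinolysis with retention, in which the five-membered alanate fixes aluminium, and then iodine, cis to the CH2O group so that only the (Z)-iodide should form.

**Step 7**
Reactants: 8 alkyl iodide; 11 (Z)-3-iodobut-2-en-1-ol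
Product: 14 (2Z,7R,8R)-8,9-bis(TBS-oxy)-3,7-dimethylnon-2-en-1-ol, via alkyllithium 12 (not isolated), via lithium alkyl(methoxy)borate 13 (not isolated)
Conditions: t-BuLi (2.1 equiv), Et2O, −78 °C; B-methoxy-9-BBN, THF, −78 °C → rt; then 11, Pd(dppf)Cl2 (5 mol%), AsPh3, K3PO4 (3 M aq), DMF, rt
Reagents that add atoms: none
Why: B-alkyl Suzuki–Miyaura coupling, in which the borate transmetalates to the vinylpalladium formed from 11 and reductive elimination proceeds with retention, so the chain should end up cis to the CH2OH group, giving the (Z)-trisubstituted C4=C5 alkene.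

**Step 8**
Reactants: 14 (Z)-allylic alcohol
Product: 15 (2Z,7R,8R)-8,9-bis(TBS-oxy)-3,7-dimethylnon-2-enal
Conditions: MnO2 (activated, excess), CH2Cl2, rt
Reagents that add atoms: none
Why: Allylic alcohol oxidation with MnO2, a neutral heterogeneous oxidant that should keep the Z geometry of the enal, which is used at once.

**Step 9**
Reactants: 15 (Z)-enal; 16 2-(prop-2-yn-1-yloxy)oxane
Product: 17 (4S,5Z,10R,11R)-11,12-bis(TBS-oxy)-6,10-dimethyl-1-(oxan-2-yloxy)dodec-5-en-2-yn-4-ol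
Conditions: Me2Zn (3 equiv), ProPhenol ligand (10 mol%, enantiomer for Re-face addition), Ph3P=O (20 mol%), toluene, 0 °C
Reagents that add atoms: none
Why: Catalytic enantioselective alkynylzinc addition to an enal under dinuclear zinc–ProPhenol catalysis should deliver the alkynyl group to the Re face and set the (S)-carbinol (C6 of the target) under catalyst control, the oxanyl acetal centre being inconsequential.

**Step 10**
Reactants: 17 propargylic alcohol
Product: 18 (4R,5Z,10R,11R)-11,12-bis(TBS-oxy)-6,10-dimethyldodeca-1,2,5-trien-4-ol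
Conditions: LiAlH4, Et2O, 0 °C → reflux
Reagents that add atoms: none
Why: Alkoxide-directed SN2′ hydride delivery (LiAlH4 reduction of a 4-alkoxybut-2-yn-1-ol), in which hydride adds to the alkyne carbon next to the carbinol and the vinylalanate expels the oxanyloxy group, should give the terminal allene without touching the carbinol centre (the descriptor changes only by priority).

**Step 11**
Reactants: 18 allenyl carbinol
Product: 19 PMB ether of 18, (4R,5Z,10R,11R)
Conditions: NaH, PMBCl, Bu4NI (cat.), DMF, 0 °C → rt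
Reagents that add atoms: 4-methoxybenzyl chloride, COc1ccc(CCl)cc1
Why: Williamson etherification gives an ether that, unlike an ester, cannot ionise next to the allene under zerovalent nickel and can later be removed oxidatively.

**Step 12**
Reactants: 19 PMB ether
Product: 20 (2R,3R,7Z,9R)-2-(TBS-oxy)-9-(PMB-oxy)-3,7-dimethyldodeca-7,10,11-trien-1-ol
Conditions: HF·pyridine, pyridine, THF, 0 °C → rt
Reagents that add atoms: none
Why: Selective desilylation, since buffered HF·pyridine should cleave the unhindered primary silyl ether much faster than the secondary one next to a branched carbon.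

**Step 13**
Reactants: 20 primary alcohol
Product: 21 (2R,3R,7Z,9R)-2-(TBS-oxy)-9-(PMB-oxy)-3,7-dimethyldodeca-7,10,11-trienal
Conditions: Dess–Martin periodinane, NaHCO3, CH2Cl2, 0 °C → rt
Reagents that add atoms: none
Why: Dess–Martin oxidation under bicarbonate buffer should give the α-silyloxy aldehyde without epimerisation at C9, and it is used directly.

**Step 14**
Reactants: 21 allenyl aldehyde
Product: 24 (4Z,6S,7R,8S,9R,10R)-9-(TBS-oxy)-6-(PMB-oxy)germacra-4,11(13)-dien-12,8-olide (trans-fused lactone), via nickelalactone 22 (not isolated), via hydroxy acid 23 (not isolated)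
Conditions: Ni(cod)2 (1.5 equiv), DBU (3 equiv), CO2 (1 atm), THF, 0 °C, 21 added over 8 h (final 2 mM), then rt; 1 M HCl work-up (0 °C); PPTS (cat.), CH2Cl2, rt
Reagents that add atoms: carbon dioxide, O=C=O
Why: Proposed new method: DBU-ligated zerovalent nickel should couple CO2 oxidatively with the terminal allene at its central carbon C11 (C11–C12 bond) to give nickelalactone 22, a 2-carboxylato-allylnickel whose σ-allyl form (Ni on C13) adds through its substituted terminus C7 to the tethered aldehyde carbon C8 in a six-membered chair transition state (C7–C8 bond), and acid work-up releases hydroxy acid 23, which lactonises. The closest known reaction types are the nickel-mediated three-component coupling of terminal allenes, CO2 and aldehydes (intermolecular, forming the same two bonds) and the intramolecular Nozaki–Hiyama–Kishi allylation of 2-(alkoxycarbonyl)allyl halides that closes ten-membered germacranolide rings. The ten-membered carbocycle closes by intramolecular SE2′ carbonyl allylation (exo addition to the C8=O group through a Zimmerman–Traxler array), and the γ-lactone then closes by 5-exo-trig acyl substitution of O8 on C12. C7 is controlled by C6 through 1,3-allylic strain (H6 eclipses the C7=C11 bond, so C8 enters anti to the C6 oxygen on the face that carries the tether), and C8 is controlled by C9 through polar Felkin–Anh addition anti to the bulky, non-chelating silyloxy group; both preferences are matched in the chair with the (E)-σ-allyl (C6 cis to the carboxylate, reached by π-allyl equilibration) and C9 equatorial, which gives the anti adduct and hence the trans-fused lactone. The step needs chemoselectivity (CO2 capture by the allene before nickel engages the aldehyde, and cyclisation over oligomerisation), to be secured by CO2 saturation and slow addition at high dilution, and regioselectivity for attack through C7 rather than C13 (ten- versus twelve-membered ring), to be secured by the cyclic six-membered transition state. The C6 oxygen is carried as an ether because an ester next to the allene would ionise under zerovalent nickel.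

**Step 15**
Reactants: 24 PMB-protected lactone
Product: 25 (4Z,6S,7R,8S,9R,10R)-9-(TBS-oxy)-6-hydroxygermacra-4,11(13)-dien-12,8-olide
Conditions: DDQ (1.3 equiv), CH2Cl2/pH 7 buffer (10:1), 0 °C
Reagents that add atoms: none
Why: Oxidative cleavage of the 4-methoxybenzyl ether by DDQ under buffered conditions should spare the silyl ether, the Z-alkene and the α-methylene lactone.

**Step 16**
Reactants: 25 allylic alcohol
Product: 26 (4R,5S,6R,7R,8S,9R,10R)-9-(TBS-oxy)-4,5-epoxy-6-hydroxygermacr-11(13)-en-12,8-olide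
Conditions: mCPBA (1.2 equiv), NaHCO3, CH2Cl2, 0 °C
Reagents that add atoms: 3-chloroperoxybenzoic acid, OOC(=O)c1cccc(Cl)c1
Why: Hydroxyl-directed peracid epoxidation, in which 1,3-allylic strain holds H6 in the alkene plane so that the hydrogen-bonded peracid should add to the C4=C5 face syn to the C6 hydroxyl (threo), giving the (4R,5S) cis-epoxide while the electron-poor exocyclic alkene stays untouched.

**Step 17**
Reactants: 26 epoxy alcohol
Product: 27 (4R,5S,6R,7R,8S,9R,10R)-9-(TBS-oxy)-4,5-epoxy-6-[(3-methylbut-2-enoyl)oxy]germacr-11(13)-en-12,8-olide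
Conditions: 3-methylbut-2-enoic acid, DCC, DMAP (cat.), CH2Cl2, 0 °C → rt
Reagents that add atoms: 3-methylbut-2-enoic acid, CC(C)=CC(=O)O
Why: Steglich esterification of the hindered secondary epoxy alcohol, where catalytic DMAP at low temperature should keep the acyl group conjugated.

**Step 18**
Reactants: 27 silyl ether
Product: 28 (4R,5S,6R,7S,8S,9R,10R)-4,5-epoxy-9-hydroxy-6-[(3-methylbut-2-enoyl)oxy]germacr-11(13)-en-12,8-olide (target)
Conditions: HF·pyridine, pyridine, THF, 0 °C → rt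
Reagents that add atoms: none
Why: Fluoride-mediated cleavage of the secondary silyl ether with pyridine-buffered HF·pyridine should spare the epoxide, the senecioate and the α-methylene lactone.

**Compound list**
1 | (R)-citronellal, (3R)-3,7-dimethyloct-6-enal | O=CC[C@H](C)CCC=C(C)C | starting material
2 | (2R,3R)-3,7-dimethyl-2-[(phenylamino)oxy]oct-6-enal | O=C[C@H](ONc1ccccc1)[C@H](C)CCC=C(C)C | intermediate
3 | (2R,3R)-3,7-dimethyl-2-[(phenylamino)oxy]oct-6-en-1-ol | OC[C@H](ONc1ccccc1)[C@H](C)CCC=C(C)C | intermediate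
4 | (2R,3R)-3,7-dimethyloct-6-ene-1,2-diol | OC[C@H](O)[C@H](C)CCC=C(C)C | intermediate
5 | (2R,3R)-1,2-bis[(tert-butyldimethylsilyl)oxy]-3,7-dimethyloct-6-ene | CC(C)(C)[Si](C)(C)OC[C@H](O[Si](C)(C)C(C)(C)C)[C@H](C)CCC=C(C)C | intermediate
6 | 3-{(3R,4R)-4,5-bis[(tert-butyldimethylsilyl)oxy]-3-methylpentyl}-5,5-dimethyl-1,2,4-trioxolane | CC(C)(C)[Si](C)(C)OC[C@H](O[Si](C)(C)C(C)(C)C)[C@H](C)CCC1OOC(C)(C)O1 | intermediate
7 | (4R,5R)-5,6-bis[(tert-butyldimethylsilyl)oxy]-4-methylhexan-1-ol | CC(C)(C)[Si](C)(C)OC[C@H](O[Si](C)(C)C(C)(C)C)[C@H](C)CCCO | intermediate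
8 | (2R,3R)-1,2-bis[(tert-butyldimethylsilyl)oxy]-6-iodo-3-methylhexane | CC(C)(C)[Si](C)(C)OC[C@H](O[Si](C)(C)C(C)(C)C)[C@H](C)CCCI | intermediate
9 | but-2-yn-1-ol | CC#CCO | starting material
10 | sodium 2,2-bis(2-methoxyethoxy)-3-methyl-2,5-dihydro-1,2-oxaluminol-2-uide (cyclic vinylalanate) | CC1=CCO[Al-]1(OCCOC)OCCOC.[Na+] | intermediate
11 | (Z)-3-iodobut-2-en-1-ol | C/C(I)=C/CO | intermediate
12 | [(4R,5R)-5,6-bis[(tert-butyldimethylsilyl)oxy]-4-methylhexyl]lithium | CC(C)(C)[Si](C)(C)OC[C@H](O[Si](C)(C)C(C)(C)C)[C@H](C)CCC[Li] | intermediate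
13 | lithium 9-[(4R,5R)-5,6-bis[(tert-butyldimethylsilyl)oxy]-4-methylhexyl]-9-methoxy-9-boranuidabicyclo[3.3.1]nonane | CC(C)(C)[Si](C)(C)OC[C@H](O[Si](C)(C)C(C)(C)C)[C@H](C)CCC[B-]1(OC)C2CCCC1CCC2.[Li+] | intermediate
14 | (2Z,7R,8R)-8,9-bis[(tert-butyldimethylsilyl)oxy]-3,7-dimethylnon-2-en-1-ol | CC(C)(C)[Si](C)(C)OC[C@H](O[Si](C)(C)C(C)(C)C)[C@H](C)CCC/C(C)=C\CO | intermediate
15 | (2Z,7R,8R)-8,9-bis[(tert-butyldimethylsilyl)oxy]-3,7-dimethylnon-2-enal | CC(C)(C)[Si](C)(C)OC[C@H](O[Si](C)(C)C(C)(C)C)[C@H](C)CCC/C(C)=C\C=O | intermediate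
16 | 2-(prop-2-yn-1-yloxy)oxane (racemic) | C#CCOC1CCCCO1 | starting material
17 | (4S,5Z,10R,11R)-11,12-bis[(tert-butyldimethylsilyl)oxy]-6,10-dimethyl-1-(oxan-2-yloxy)dodec-5-en-2-yn-4-ol (both epimers at the oxane acetal carbon) | CC(C)(C)[Si](C)(C)OC[C@H](O[Si](C)(C)C(C)(C)C)[C@H](C)CCC/C(C)=C\[C@H](O)C#CCOC1CCCCO1 | intermediate
18 | (4R,5Z,10R,11R)-11,12-bis[(tert-butyldimethylsilyl)oxy]-6,10-dimethyldodeca-1,2,5-trien-4-ol | CC(C)(C)[Si](C)(C)OC[C@H](O[Si](C)(C)C(C)(C)C)[C@H](C)CCC/C(C)=C\[C@H](O)C=C=C | intermediate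
19 | (4R,5Z,10R,11R)-11,12-bis[(tert-butyldimethylsilyl)oxy]-4-[(4-methoxybenzyl)oxy]-6,10-dimethyldodeca-1,2,5-triene | CC(C)(C)[Si](C)(C)OC[C@H](O[Si](C)(C)C(C)(C)C)[C@H](C)CCC/C(C)=C\[C@H](OCc1ccc(OC)cc1)C=C=C | intermediate
20 | (2R,3R,7Z,9R)-2-[(tert-butyldimethylsilyl)oxy]-9-[(4-methoxybenzyl)oxy]-3,7-dimethyldodeca-7,10,11-trien-1-ol | OC[C@H](O[Si](C)(C)C(C)(C)C)[C@H](C)CCC/C(C)=C\[C@H](OCc1ccc(OC)cc1)C=C=C | intermediate
21 | (2R,3R,7Z,9R)-2-[(tert-butyldimethylsilyl)oxy]-9-[(4-methoxybenzyl)oxy]-3,7-dimethyldodeca-7,10,11-trienal | O=C[C@H](O[Si](C)(C)C(C)(C)C)[C@H](C)CCC/C(C)=C\[C@H](OCc1ccc(OC)cc1)C=C=C | intermediate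
22 | nickelalactone (1-oxa-2-nickelacyclopentan-5-one carrying the (E)-alkylidene chain of 21 at C4; σ-allyl form, DBU ligands on nickel not drawn) | O=C[C@H](O[Si](C)(C)C(C)(C)C)[C@H](C)CCC/C(C)=C\[C@H](OCc1ccc(OC)cc1)/C=C2\C(=O)O[Ni]C2 | intermediate
23 | (4Z,6S,7S,8S,9R,10R)-9-[(tert-butyldimethylsilyl)oxy]-8-hydroxy-6-[(4-methoxybenzyl)oxy]germacra-4,11(13)-dien-12-oic acid | O[C@@H]1[C@H](O[Si](C)(C)C(C)(C)C)[C@H](C)CCC/C(C)=C\[C@H](OCc2ccc(OC)cc2)[C@H]1C(=C)C(=O)O | intermediate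
24 | (4Z,6S,7R,8S,9R,10R)-9-[(tert-butyldimethylsilyl)oxy]-6-[(4-methoxybenzyl)oxy]germacra-4,11(13)-dien-12,8-olide | C=C1C(=O)O[C@@H]2[C@H](O[Si](C)(C)C(C)(C)C)[C@H](C)CCC/C(C)=C\[C@H](OCc3ccc(OC)cc3)[C@@H]12 | intermediate
25 | (4Z,6S,7R,8S,9R,10R)-9-[(tert-butyldimethylsilyl)oxy]-6-hydroxygermacra-4,11(13)-dien-12,8-olide | C=C1C(=O)O[C@@H]2[C@H](O[Si](C)(C)C(C)(C)C)[C@H](C)CCC/C(C)=C\[C@H](O)[C@@H]12 | intermediate
26 | (4R,5S,6R,7R,8S,9R,10R)-9-[(tert-butyldimethylsilyl)oxy]-4,5-epoxy-6-hydroxygermacr-11(13)-en-12,8-olide | C=C1C(=O)O[C@@H]2[C@H](O[Si](C)(C)C(C)(C)C)[C@H](C)CCC[C@@]3(C)O[C@H]3[C@H](O)[C@@H]12 | intermediate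
27 | (4R,5S,6R,7R,8S,9R,10R)-9-[(tert-butyldimethylsilyl)oxy]-4,5-epoxy-6-[(3-methylbut-2-enoyl)oxy]germacr-11(13)-en-12,8-olide | C=C1C(=O)O[C@@H]2[C@H](O[Si](C)(C)C(C)(C)C)[C@H](C)CCC[C@@]3(C)O[C@H]3[C@H](OC(=O)C=C(C)C)[C@@H]12 | intermediate
28 | (4R,5S,6R,7S,8S,9R,10R)-4,5-epoxy-9-hydroxy-6-[(3-methylbut-2-enoyl)oxy]germacr-11(13)-en-12,8-olide | C=C1C(=O)O[C@@H]2[C@H](O)[C@H](C)CCC[C@@]3(C)O[C@H]3[C@H](OC(=O)C=C(C)C)[C@@H]12 | target

**Step count**
Total: 18 steps. Longest linear sequence: 17 steps (steps 1–5 and 7–18); step 6 prepares the coupling partner.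

**Steps most likely to fail**

Step 14 (Proposed new method). Zerovalent nickel may engage the aldehyde or oligomerise the allene before CO2 is captured. The allylnickel may attack through C13, lose the C6 ether by β-elimination, or add with poor facial selectivity. DBU may epimerise C9. The fallback uses known chemistry, an intramolecular Nozaki–Hiyama–Kishi allylation of a 2-(methoxycarbonyl)allyl bromide; it sets out from 17 and comes back at 24. Compound 17 is converted (NaH, PMBCl) into its 4-methoxybenzyl ether F1. The oxanyl group is removed (PPTS, EtOH) to give propargylic alcohol F2. Palladium-catalysed syn-hydrostannation (Bu3SnH, PdCl2(PPh3)2) places tin next to the CH2OH group to give vinylstannane F3, and iodinolysis gives vinyl iodide F4. Methoxycarbonylation (Pd(PPh3)4, CO, MeOH, Et3N) gives hydroxymethyl enoate F5, and Appel bromination (CBr4, PPh3) gives allylic bromide F6. Buffered HF·pyridine frees primary alcohol F7, and Dess–Martin oxidation gives bromo aldehyde F8. CrCl2 in THF/DMF at high dilution forms allylchromium dichloride F9, which equilibrates by 1,3-metallotropy and closes the ten-membered ring to hydroxy ester F10 under the same allylic-strain and Felkin–Anh control. PPTS-catalysed lactonisation of F10 then gives 24.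

Step 9. The enantioselectivity may erode, or the Z-enal may isomerise to the E-enal under the zinc conditions. The fallback sets out from 15 and comes back at 17. The lithium acetylide of 16 (n-BuLi, THF, −78 °C) is added to 15 to give the epimeric carbinols F11. MnO2 oxidation gives ynone F12. Corey–Bakshi–Shibata reduction (the oxazaborolidine enantiomer that delivers hydride to the Re face, catecholborane, toluene, −78 °C) returns 17.

Step 16. The ring conformation may override the allylic-strain and hydroxyl-directing model and give poor facial selectivity. The fallback sets out from 18 and comes back at 26; it moves the epoxidation to the open-chain stage, where hydroxyl-directed threo epoxidation of (Z)-allylic alcohols under 1,3-allylic strain is reliable. mCPBA on 18 gives epoxy allenol F13. Neutral 4-methoxybenzylation (2-(4-methoxybenzyloxy)-4-methylquinoline, MeOTf, MgO, PhCF3), which avoids Payne rearrangement, gives ether F14. Buffered HF·pyridine gives primary alcohol F15, and Dess–Martin oxidation gives aldehyde F16. The conditions of step 14, with a pH 5 buffered work-up, lead through nickelalactone F17 and hydroxy acid F18 to epoxy lactone F19. DDQ then gives 26.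

**Further compounds**
F1 | step 14 | (4S,5Z,10R,11R)-11,12-bis[(tert-butyldimethylsilyl)oxy]-4-[(4-methoxybenzyl)oxy]-6,10-dimethyl-1-(oxan-2-yloxy)dodec-5-en-2-yne | CC(C)(C)[Si](C)(C)OC[C@H](O[Si](C)(C)C(C)(C)C)[C@H](C)CCC/C(C)=C\[C@H](OCc1ccc(OC)cc1)C#CCOC1CCCCO1
F2 | step 14 | (4S,5Z,10R,11R)-11,12-bis[(tert-butyldimethylsilyl)oxy]-4-[(4-methoxybenzyl)oxy]-6,10-dimethyldodec-5-en-2-yn-1-ol | CC(C)(C)[Si](C)(C)OC[C@H](O[Si](C)(C)C(C)(C)C)[C@H](C)CCC/C(C)=C\[C@H](OCc1ccc(OC)cc1)C#CCO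
F3 | step 14 | (2E,4S,5Z,10R,11R)-11,12-bis[(tert-butyldimethylsilyl)oxy]-4-[(4-methoxybenzyl)oxy]-6,10-dimethyl-2-(tributylstannyl)dodeca-2,5-dien-1-ol | CC(C)(C)[Si](C)(C)OC[C@H](O[Si](C)(C)C(C)(C)C)[C@H](C)CCC/C(C)=C\[C@H](OCc1ccc(OC)cc1)/C=C(\CO)[Sn](CCCC)(CCCC)CCCC
F4 | step 14 | (2E,4S,5Z,10R,11R)-11,12-bis[(tert-butyldimethylsilyl)oxy]-2-iodo-4-[(4-methoxybenzyl)oxy]-6,10-dimethyldodeca-2,5-dien-1-ol | CC(C)(C)[Si](C)(C)OC[C@H](O[Si](C)(C)C(C)(C)C)[C@H](C)CCC/C(C)=C\[C@H](OCc1ccc(OC)cc1)/C=C(\CO)I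
F5 | step 14 | methyl (2E,4S,5Z,10R,11R)-11,12-bis[(tert-butyldimethylsilyl)oxy]-2-(hydroxymethyl)-4-[(4-methoxybenzyl)oxy]-6,10-dimethyldodeca-2,5-dienoate | CC(C)(C)[Si](C)(C)OC[C@H](O[Si](C)(C)C(C)(C)C)[C@H](C)CCC/C(C)=C\[C@H](OCc1ccc(OC)cc1)/C=C(\CO)C(=O)OC
F6 | step 14 | methyl (2Z,4S,5Z,10R,11R)-2-(bromomethyl)-11,12-bis[(tert-butyldimethylsilyl)oxy]-4-[(4-methoxybenzyl)oxy]-6,10-dimethyldodeca-2,5-dienoate | CC(C)(C)[Si](C)(C)OC[C@H](O[Si](C)(C)C(C)(C)C)[C@H](C)CCC/C(C)=C\[C@H](OCc1ccc(OC)cc1)/C=C(\CBr)C(=O)OC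
F7 | step 14 | methyl (2Z,4S,5Z,10R,11R)-2-(bromomethyl)-11-[(tert-butyldimethylsilyl)oxy]-12-hydroxy-4-[(4-methoxybenzyl)oxy]-6,10-dimethyldodeca-2,5-dienoate | OC[C@H](O[Si](C)(C)C(C)(C)C)[C@H](C)CCC/C(C)=C\[C@H](OCc1ccc(OC)cc1)/C=C(\CBr)C(=O)OC
F8 | step 14 | methyl (2Z,4S,5Z,10R,11R)-2-(bromomethyl)-11-[(tert-butyldimethylsilyl)oxy]-4-[(4-methoxybenzyl)oxy]-6,10-dimethyl-12-oxododeca-2,5-dienoate | O=C[C@H](O[Si](C)(C)C(C)(C)C)[C@H](C)CCC/C(C)=C\[C@H](OCc1ccc(OC)cc1)/C=C(\CBr)C(=O)OC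
F9 | step 14 | allylchromium dichloride derived from F8 (CrCl2 group in place of bromine) | O=C[C@H](O[Si](C)(C)C(C)(C)C)[C@H](C)CCC/C(C)=C\[C@H](OCc1ccc(OC)cc1)/C=C(\C[Cr](Cl)Cl)C(=O)OC
F10 | step 14 | methyl (4Z,6S,7S,8S,9R,10R)-9-[(tert-butyldimethylsilyl)oxy]-8-hydroxy-6-[(4-methoxybenzyl)oxy]germacra-4,11(13)-dien-12-oate | O[C@@H]1[C@H](O[Si](C)(C)C(C)(C)C)[C@H](C)CCC/C(C)=C\[C@H](OCc2ccc(OC)cc2)[C@H]1C(=C)C(=O)OC
F11 | step 9 | (5Z,10R,11R)-11,12-bis[(tert-butyldimethylsilyl)oxy]-6,10-dimethyl-1-(oxan-2-yloxy)dodec-5-en-2-yn-4-ol (both C4 epimers) | CC(C)(C)[Si](C)(C)OC[C@H](O[Si](C)(C)C(C)(C)C)[C@H](C)CCC/C(C)=C\C(O)C#CCOC1CCCCO1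
F12 | step 9 | (5Z,10R,11R)-11,12-bis[(tert-butyldimethylsilyl)oxy]-6,10-dimethyl-1-(oxan-2-yloxy)dodec-5-en-2-yn-4-one | CC(C)(C)[Si](C)(C)OC[C@H](O[Si](C)(C)C(C)(C)C)[C@H](C)CCC/C(C)=C\C(=O)C#CCOC1CCCCO1
F13 | step 16 | (1R)-1-[(2S,3R)-3-{(4R,5R)-5,6-bis[(tert-butyldimethylsilyl)oxy]-4-methylhexyl}-3-methyloxiran-2-yl]buta-2,3-dien-1-ol | CC(C)(C)[Si](C)(C)OC[C@H](O[Si](C)(C)C(C)(C)C)[C@H](C)CCC[C@@]1(C)O[C@H]1[C@H](O)C=C=C
F14 | step 16 | 4-methoxybenzyl ether of F13 | CC(C)(C)[Si](C)(C)OC[C@H](O[Si](C)(C)C(C)(C)C)[C@H](C)CCC[C@@]1(C)O[C@H]1[C@H](OCc1ccc(OC)cc1)C=C=C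
F15 | step 16 | (2R,3R)-2-[(tert-butyldimethylsilyl)oxy]-6-[(2R,3S)-3-{(1R)-1-[(4-methoxybenzyl)oxy]buta-2,3-dien-1-yl}-2-methyloxiran-2-yl]-3-methylhexan-1-ol | OC[C@H](O[Si](C)(C)C(C)(C)C)[C@H](C)CCC[C@@]1(C)O[C@H]1[C@H](OCc1ccc(OC)cc1)C=C=C
F16 | step 16 | (2R,3R)-2-[(tert-butyldimethylsilyl)oxy]-6-[(2R,3S)-3-{(1R)-1-[(4-methoxybenzyl)oxy]buta-2,3-dien-1-yl}-2-methyloxiran-2-yl]-3-methylhexanal | O=C[C@H](O[Si](C)(C)C(C)(C)C)[C@H](C)CCC[C@@]1(C)O[C@H]1[C@H](OCc1ccc(OC)cc1)C=C=C
F17 | step 16 | nickelalactone derived from F16 (epoxide analogue of 22, DBU ligands not drawn) | O=C[C@H](O[Si](C)(C)C(C)(C)C)[C@H](C)CCC[C@@]1(C)O[C@H]1[C@H](OCc1ccc(OC)cc1)/C=C2\C(=O)O[Ni]C2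
F18 | step 16 | (4R,5S,6R,7S,8S,9R,10R)-9-[(tert-butyldimethylsilyl)oxy]-4,5-epoxy-8-hydroxy-6-[(4-methoxybenzyl)oxy]germacr-11(13)-en-12-oic acid | O[C@@H]1[C@H](O[Si](C)(C)C(C)(C)C)[C@H](C)CCC[C@@]2(C)O[C@H]2[C@H](OCc2ccc(OC)cc2)[C@H]1C(=C)C(=O)O
F19 | step 16 | (4R,5S,6R,7R,8S,9R,10R)-9-[(tert-butyldimethylsilyl)oxy]-4,5-epoxy-6-[(4-methoxybenzyl)oxy]germacr-11(13)-en-12,8-olide | C=C1C(=O)O[C@@H]2[C@H](O[Si](C)(C)C(C)(C)C)[C@H](C)CCC[C@@]3(C)O[C@H]3[C@H](OCc4ccc(OC)cc4)[C@@H]12
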